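In a one-step world that consumes reagent, product follows the reagent lost, and the violet readings level off at 69.8%, next to the 0.70 equiv of reagent charged, so the violet flask is counted here by its fraction left: c(reagent) over its charge.

all flasks: substrate 0.16 M
- violet: reagent 0.70 equiv; initiator 1 mol%; the very flask that is asked about, followed so far
- amber: reagent 0.70 equiv; initiator 2 mol%; run made earlier
- flask: reagent 0.700 equiv; initiator 1 mol%; time 50 min

violet run (percent of the substrate charged)

| time / min | product / % |
|---|---|
| 6.00 | 44.1 |
| 12.0 | 61.9 |
| 20.0 | 67.7 |
| 25.0 | 69.5 |
| 30.0 | 69.5 |
| 40.0 | 69.8 |

amber run (percent of the substrate charged)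

| time / s | product / % |
|---|---|
| 10.0 | 3.4 |
| 20.0 | 5.2 |
| 30.0 | 7.9 |
| 40.0 | 10.4 |
| 50.0 | 12.6 |
| 60.0 | 15.5 |

(standard deviation of a reading: 0.5 percentage points)

- in percentages every species weighs as the substrate in it: one ended chains A counts as two
- product taken out counts as made
- the earlier runs were read with a standard deviation of 0.5 percentage points
- steps that have been proposed: 2 second chain carrier -> ended chains B; reagent + first chain carrier -> product + second chain carrier; substrate + initiating radical -> capped initiator + first chain carrier; substrate + second chain carrier -> released group + first chain carrier; initiator -> 2 initiating radical; 2 first chain carrier -> ended chains A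
- additions bring no volume worth counting

- birch: at 50 min add reagent, 50.0% of the amount charged, then wait 1.5 h
- maple: change nothing and wait 1.5 h more
- alder: at 50 min add substrate, 50.0% of the amount charged, then wait 1.5 h
- cedar: at 50 min take out 90% of the product then present, then wait 1.5 h

* product, in percent of the substrate first charged, at 50 min
* which option adds most product ("none" when 2 percentage points or less is all one gets) (birch / maple / alder / cedar / none)
* product present, with what was taken out counted in, in percent of the substrate first charged, after alder
* product present, with what was taken out counted in, in percent of the substrate first charged, after cedar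

The first violet reading, at 6.00 min, leaves a fraction 37.0%. Read as a pseudo-first-order fall, that gives 4.18 min, the reagent half-life: the time in which the fraction left drops by a factor of 2. The time 50 min holds 12.0 such half-lives, so this reckoning has a fraction 0.0252% left and product at 70.0%.

The reagent still in the flask is worth 0.018 percentage points, less than the 2 points margin, so maple, alder and cedar should each stay near 70.0%. Birch brings reagent worth 35.0% of the substrate charged against 30.0% of substrate left, so this reckoning expects a gain of 30 points and picks birch.

The forecast gave 69.9% (69.4% to 70.1%), birch as best, and 70% after alder and 70% after cedar, opening with “Reagent is the limiting partner”.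

The flask gives 70.0%. Birch adds 30 points, while maple, alder and cedar each add 0.018 points, which leaves 70.0% after alder and 70.0% after cedar.

    2 second chain carrier → ended chains B (k = 4.10 × 10⁶ M⁻¹ s⁻¹)
    reagent + first chain carrier → product + second chain carrier (k = 1.10 × 10⁵ M⁻¹ s⁻¹)
    substrate + initiating radical → capped initiator + first chain carrier (k = 6.40 × 10⁶ M⁻¹ s⁻¹)
    substrate + second chain carrier → released group + first chain carrier (k = 57000 M⁻¹ s⁻¹)
    initiator → 2 initiating radical (k = 4.20 × 10⁻⁵ s⁻¹)
    2 first chain carrier → ended chains A (k = 1.00 × 10⁸ M⁻¹ s⁻¹)

At 4.18 min the violet flask loses reagent to product with a half-life of 4.2 min, far shorter than the 4.6 h of initiator, and at 50.0 min it holds 0.026% of its reagent and 88% of its initiator. Carried to the neighbour charged with 0.420 equiv of reagent, the half-life of 4.18 min gives a fraction 0.0252% left and product at 42.0%; that flask shows 0.025% of its reagent and product at 42.0%.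

The readings come from a simulation for an exercise; the scatter is artificial.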